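**Retrosynthetic overview**
1. The C6–allyl bond is made last, by decarboxylative asymmetric allylic alkylation (zerovalent palladium) of the allyl dienol carbonate of (R)-4-aryloxy-3,4-dimethoxycyclohex-2-enone.
2. The C3–OMe group comes from methoxide addition–elimination on a β-phenylthio enone. That enone is made from (R)-4-aryloxy-4-methoxycyclohex-2-enone by thiol addition and NCS oxidation.
3. The C4 ketal centre is the first stereocentre. It is set by ene-reductase desymmetrisation of the achiral 4-aryloxy-4-methoxycyclohexa-2,5-dienone.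
4. The mixed ketal comes from PhI(OAc)2/MeOH dearomatisation of a 4-aryloxyphenol. The diaryl ether comes from SNAr of 2-allyl-4,5-dimethoxyphenol (O-allylation/Claisen of 3,4-dimethoxyphenol) on 4-fluorobenzaldehyde, followed by Dakin oxidation.
5. Ring order: no ring is built from an open chain. Ring A (dimethoxyarene) and ring B (fluorobenzaldehyde ring) are bought and joined through the ether oxygen, then ring B is dearomatised and half-reduced to the cyclohexenone.

Assumption: the ene-reductase (step 6) and the ligand antipode (step 11) are taken to give the drawn sense; both exist in stereocomplementary forms, so the choice is confirmed in a test run by chiral HPLC.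

**Step 1**
Reactants: 1 3,4-dimethoxyphenol; 2 allyl bromide
Product: 3 4-(allyloxy)-1,2-dimethoxybenzene
Conditions: K2CO3, acetone, reflux
Reagents that add atoms: allyl bromide (2), C=CCBr
Why: Williamson ether synthesis, in which the phenoxide displaces bromide from the unhindered allylic halide at oxygen only.

**Step 2**
Reactants: 3 4-(allyloxy)-1,2-dimethoxybenzene
Product: 4 2-allyl-4,5-dimethoxyphenol
Conditions: N,N-diethylaniline, 190 °C, N2
Reagents that add atoms: none
Why: Aromatic Claisen rearrangement ([3,3]-sigmatropic shift) delivers the allyl group to the less hindered ortho carbon (not the one flanked by OMe), and tautomerisation restores the phenol.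

**Step 3**
Reactants: 4 2-allyl-4,5-dimethoxyphenol; 5 4-fluorobenzaldehyde
Product: 6 4-(2-allyl-4,5-dimethoxyphenoxy)benzaldehyde
Conditions: K2CO3, DMF, 120 °C, N2
Reagents that add atoms: 4-fluorobenzaldehyde (5), O=Cc1ccc(F)cc1
Why: Nucleophilic aromatic substitution (SNAr), in which the para-formyl group activates fluoride toward the phenoxide and the weak carbonate base does not isomerise the allyl group.

**Step 4**
Reactants: 6 4-(2-allyl-4,5-dimethoxyphenoxy)benzaldehyde
Product: 8 4-(2-allyl-4,5-dimethoxyphenoxy)phenol, via aryl formate 7 (not isolated)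
Conditions: 30% H2O2, cat. H2SO4, MeOH, rt
Reagents that add atoms: hydrogen peroxide, OO
Why: Dakin-type Baeyer–Villiger oxidation, in which the p-aryloxy-substituted ring migrates to oxygen, the formate is methanolysed in situ, and acidic H2O2 does not epoxidise the terminal alkene.

**Step 5**
Reactants: 8 4-(2-allyl-4,5-dimethoxyphenoxy)phenol
Product: 9 4-(2-allyl-4,5-dimethoxyphenoxy)-4-methoxycyclohexa-2,5-dien-1-one (achiral)
Conditions: PhI(OAc)2 (1.05 equiv), MeOH, 0 °C, 15 min, then cold aq NaHCO3; Et3N-washed silica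
Reagents that add atoms: methanol, CO
Why: Oxidative phenol dearomatisation with a trivalent iodine reagent, in which the aryloxy-stabilised phenoxenium ion is trapped by methanol at the para carbon to give the mixed quinone monoketal, still achiral because its two enone arms are identical.

**Step 6**
Reactants: 9 4-(2-allyl-4,5-dimethoxyphenoxy)-4-methoxycyclohexa-2,5-dien-1-one
Product: 10 (R)-4-(2-allyl-4,5-dimethoxyphenoxy)-4-methoxycyclohex-2-en-1-one
Conditions: ene-reductase (Old Yellow Enzyme family, flavin-dependent; YqjM/OPR3-type panel hit), NAD+ (cat.), HCO2Na, formate dehydrogenase, KH2PO4/K2HPO4 buffer pH 7.0, 10% DMSO, 30 °C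
Reagents that add atoms: none
Why: Desymmetrising biocatalytic conjugate reduction (trans-addition of flavin hydride to C-beta and a tyrosine proton to C-alpha), in which the pocket turns the small OMe toward the flavin and the large aryloxy away so only one enantiotopic arm is reduced, making C4 the first stereocentre (R), and the hindered 4,4-disubstituted enone is not reduced further.

**Step 7**
Reactants: 10 (R)-4-(2-allyl-4,5-dimethoxyphenoxy)-4-methoxycyclohex-2-en-1-one; 11 thiophenol
Product: 12 (4R)-4-(2-allyl-4,5-dimethoxyphenoxy)-4-methoxy-3-(phenylthio)cyclohexan-1-one (C3 epimers)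
Conditions: PhSH, Et3N (10 mol %), CH2Cl2, 0 °C to rt, dark, N2
Reagents that add atoms: thiophenol (11), Sc1ccccc1
Why: Base-catalysed sulfa-Michael addition, in which the soft thiolate adds only to enone carbon C3 while the allyl group and ketal are inert, and the new C3 centre is of no consequence because it becomes sp2 again in step 8.

**Step 8**
Reactants: 12 (4R)-4-(2-allyl-4,5-dimethoxyphenoxy)-4-methoxy-3-(phenylthio)cyclohexan-1-one
Product: 14 (R)-4-(2-allyl-4,5-dimethoxyphenoxy)-4-methoxy-3-(phenylthio)cyclohex-2-en-1-one, via alpha-chloro sulfide 13 (not isolated)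
Conditions: N-chlorosuccinimide (1.0 equiv), K2CO3 (solid), CH2Cl2, 0 °C to rt
Reagents that add atoms: none
Why: Pummerer-type oxidation of a beta-keto sulfide, in which S-chlorination collapses to the alpha-chloro sulfide and HCl is lost toward the acidic C2–H (C4 has no H) to give the vinylogous thioester, while solid K2CO3 keeps the medium acid-free for the ketal.

**Step 9**
Reactants: 14 (R)-4-(2-allyl-4,5-dimethoxyphenoxy)-4-methoxy-3-(phenylthio)cyclohex-2-en-1-one
Product: 15 (R)-4-(2-allyl-4,5-dimethoxyphenoxy)-3,4-dimethoxycyclohex-2-en-1-one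
Conditions: NaOMe, MeOH, 0 °C to rt
Reagents that add atoms: sodium methoxide, [Na+].[O-]C
Why: Nucleophilic vinylic substitution (addition–elimination), in which methoxide adds at C3 and the much better leaving group thiolate is expelled, placing OMe regiospecifically at C3 while the base-stable ketal centre C4 is untouched.

**Step 10**
Reactants: 15 (R)-4-(2-allyl-4,5-dimethoxyphenoxy)-3,4-dimethoxycyclohex-2-en-1-one; 16 allyl chloroformate
Product: 18 allyl (R)-4-(2-allyl-4,5-dimethoxyphenoxy)-4,5-dimethoxycyclohexa-1,5-dien-1-yl carbonate, via potassium dienolate 17 (not isolated)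
Conditions: KN(SiMe3)2, THF, −78 °C; then allyl chloroformate, −78 °C
Reagents that add atoms: allyl chloroformate (16), C=CCOC(=O)Cl
Why: Kinetic alpha-prime deprotonation of the vinylogous ester (Stork–Danheiser regiochemistry, C6 being the only enolisable site) followed by O-acylation of the potassium dienolate with the hard chloroformate.

**Step 11**
Reactants: 18 allyl (R)-4-(2-allyl-4,5-dimethoxyphenoxy)-4,5-dimethoxycyclohexa-1,5-dien-1-yl carbonate
Product: 19 (4R,6S)-6-allyl-4-(2-allyl-4,5-dimethoxyphenoxy)-3,4-dimethoxycyclohex-2-en-1-one (allyl cis to aryloxy; target)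
Conditions: Pd2(dba)3·CHCl3 (2.5 mol %), (R,R)-ANDEN-phenyl Trost ligand (5.5 mol %), 1,4-dioxane, 23 °C; Et3N-washed silica
Reagents that add atoms: none
Why: Decarboxylative asymmetric allylic alkylation (Tsuji–Trost type), in which ionisation and CO2 loss give a pi-allylpalladium/dienolate pair that recombines only at C6, the ligand pocket selects the enolate face cis to the aryloxy group (6S), and the neutral medium spares both the new tertiary centre and the acid-labile ketal.

**Compound list**
1 | 3,4-dimethoxyphenol | COc1ccc(O)cc1OC | starting material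
2 | allyl bromide | C=CCBr | starting material
3 | 4-(allyloxy)-1,2-dimethoxybenzene | C=CCOc1ccc(OC)c(OC)c1 | intermediate
4 | 2-allyl-4,5-dimethoxyphenol | C=CCc1cc(OC)c(OC)cc1O | intermediate
5 | 4-fluorobenzaldehyde | O=Cc1ccc(F)cc1 | starting material
6 | 4-(2-allyl-4,5-dimethoxyphenoxy)benzaldehyde | C=CCc1cc(OC)c(OC)cc1Oc1ccc(C=O)cc1 | intermediate
7 | 4-(2-allyl-4,5-dimethoxyphenoxy)phenyl formate (not isolated) | C=CCc1cc(OC)c(OC)cc1Oc1ccc(OC=O)cc1 | intermediate
8 | 4-(2-allyl-4,5-dimethoxyphenoxy)phenol | C=CCc1cc(OC)c(OC)cc1Oc1ccc(O)cc1 | intermediate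
9 | 4-(2-allyl-4,5-dimethoxyphenoxy)-4-methoxycyclohexa-2,5-dien-1-one (achiral) | C=CCc1cc(OC)c(OC)cc1OC1(OC)C=CC(=O)C=C1 | intermediate
10 | (R)-4-(2-allyl-4,5-dimethoxyphenoxy)-4-methoxycyclohex-2-en-1-one | C=CCc1cc(OC)c(OC)cc1O[C@]1(OC)CCC(=O)C=C1 | intermediate
11 | thiophenol | Sc1ccccc1 | starting material
12 | (4R)-4-(2-allyl-4,5-dimethoxyphenoxy)-4-methoxy-3-(phenylthio)cyclohexan-1-one (C3 epimers) | C=CCc1cc(OC)c(OC)cc1O[C@]1(OC)CCC(=O)CC1Sc1ccccc1 | intermediate
13 | (4R)-4-(2-allyl-4,5-dimethoxyphenoxy)-3-chloro-4-methoxy-3-(phenylthio)cyclohexan-1-one (not isolated) | C=CCc1cc(OC)c(OC)cc1O[C@]1(OC)CCC(=O)CC1(Cl)Sc1ccccc1 | intermediate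
14 | (R)-4-(2-allyl-4,5-dimethoxyphenoxy)-4-methoxy-3-(phenylthio)cyclohex-2-en-1-one | C=CCc1cc(OC)c(OC)cc1O[C@]1(OC)CCC(=O)C=C1Sc1ccccc1 | intermediate
15 | (R)-4-(2-allyl-4,5-dimethoxyphenoxy)-3,4-dimethoxycyclohex-2-en-1-one | C=CCc1cc(OC)c(OC)cc1O[C@]1(OC)CCC(=O)C=C1OC | intermediate
16 | allyl chloroformate | C=CCOC(=O)Cl | starting material
17 | potassium dienolate of 15 (not isolated) | C=CCc1cc(OC)c(OC)cc1O[C@]1(OC)CC=C([O-])C=C1OC.[K+] | intermediate
18 | allyl (R)-4-(2-allyl-4,5-dimethoxyphenoxy)-4,5-dimethoxycyclohexa-1,5-dien-1-yl carbonate | C=CCc1cc(OC)c(OC)cc1O[C@]1(OC)CC=C(OC(=O)OCC=C)C=C1OC | intermediate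
19 | (4R,6S)-6-allyl-4-(2-allyl-4,5-dimethoxyphenoxy)-3,4-dimethoxycyclohex-2-en-1-one | C=CCc1cc(OC)c(OC)cc1O[C@]1(OC)C[C@H](CC=C)C(=O)C=C1OC | target

**Total step count:** 11. **Longest linear sequence:** 11 (from 1).

**Three steps most likely to fail**

Risk at step 6. The bulky, poorly soluble and hydrolysis-prone dienone may be a poor enzyme substrate, or the panel may give the wrong sense. The fallback sets out from 9 and comes back at 10. The biocatalyst is replaced by a copper hydride desymmetrising hydrosilylation (Cu(OAc)2, the enantiomer of DTBM-SEGPHOS that leads to (R)-10, (EtO)2MeSiH, toluene, −40 °C). This gives the diethoxy(methyl)silyl dienol ether F1, which is hydrolysed with pH 7 buffer/THF to 10. Both ligand antipodes are sold, so the sense can be matched.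

Risk at step 8. Traces of HCl or PhSCl could aromatise the ketal ring or attack the allyl group or the electron-rich arene. The fallback sets out from 10 and comes back at 15, and it avoids sulfur altogether.
- Copper-catalysed conjugate borylation (CuCl, NaOt-Bu, Xantphos, B2pin2, MeOH, THF) gives the beta-boryl ketone F2.
- NaBO3·4H2O gives the beta-hydroxy ketone F3.
- Dess–Martin periodinane/NaHCO3 gives the cyclohexane-1,3-dione F4.
- TMSCHN2 in toluene/MeOH O-methylates F4 to 15 together with the regioisomeric vinylogous ester F5.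
- F5 is removed by chromatography and hydrolysed with LiOH back to F4 for another pass.

Risk at step 11. The catalyst and the C4 centre may be mismatched, giving low dr, or proton exchange may erode the tertiary centre. The fallback sets out from 15 and comes back at 19. It is a substrate-controlled Stork–Danheiser alkylation (LiN(i-Pr)2, THF, −78 °C, then allyl bromide 2). This gives 19 mixed with the C6 epimer F6. The two are separated on Et3N-washed silica, and F6 is re-equilibrated at C6 with DBU in toluene and recycled.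

**Further compounds**
F1 | step 6 | (R)-[4-(2-allyl-4,5-dimethoxyphenoxy)-4-methoxycyclohexa-1,5-dien-1-yl]oxy-diethoxy(methyl)silane | C=CCc1cc(OC)c(OC)cc1O[C@]1(OC)CC=C(O[Si](C)(OCC)OCC)C=C1
F2 | step 8 | (4R)-4-(2-allyl-4,5-dimethoxyphenoxy)-4-methoxy-3-(4,4,5,5-tetramethyl-1,3,2-dioxaborolan-2-yl)cyclohexan-1-one (C3 epimers) | C=CCc1cc(OC)c(OC)cc1O[C@]1(OC)CCC(=O)CC1B2OC(C)(C)C(C)(C)O2
F3 | step 8 | (4R)-4-(2-allyl-4,5-dimethoxyphenoxy)-3-hydroxy-4-methoxycyclohexan-1-one (C3 epimers) | C=CCc1cc(OC)c(OC)cc1O[C@]1(OC)CCC(=O)CC1O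
F4 | step 8 | (R)-4-(2-allyl-4,5-dimethoxyphenoxy)-4-methoxycyclohexane-1,3-dione | C=CCc1cc(OC)c(OC)cc1O[C@]1(OC)CCC(=O)CC1=O
F5 | step 8 | (R)-6-(2-allyl-4,5-dimethoxyphenoxy)-3,6-dimethoxycyclohex-2-en-1-one | C=CCc1cc(OC)c(OC)cc1O[C@]1(OC)CCC(OC)=CC1=O
F6 | step 11 | (4R,6R)-6-allyl-4-(2-allyl-4,5-dimethoxyphenoxy)-3,4-dimethoxycyclohex-2-en-1-one | C=CCc1cc(OC)c(OC)cc1O[C@]1(OC)C[C@@H](CC=C)C(=O)C=C1OC
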